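**Retrosynthetic overview**

1. Feature: the trisubstituted C7=C8 alkene on the quaternary C6 of the 1,2-dioxane (ring A = O1–O2–C3–C4–C5–C6). C8 carries C9H2 trans and ethyl cis to C6, so C8–C9 and C8–ethyl are both cut back to one C7=C8Br2 unit (two stereospecific Negishi couplings: C9–C14 alkyl iodide, then Et2Zn).
2. C2–C3 is cut last: C3 methoxy peroxyacetal (peroxycarbenium ion) plus the bis-silyl ketene acetal of acetic acid.
3. Dibromide ⇐ C6 aldehyde ⇐ glycol cleavage. Ring A, the only ring, is closed before that at O2–C3 by peroxyacetalisation of a C6 hydroperoxide, which comes from H2O2 opening (inversion) of a Sharpless epoxide.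
4. Backbone C3–C7 ⇐ Evans propargylation (C4), alkyne hydroxymethylation, hydroalumination–iodination, Negishi ethylation. Iodide ⇐ Evans ethylation of an (E)-hex-3-enoyl imide (C10).

Key step: step 19

Remark: atoms keep their target numbers (C1/C2 acetic acid carbons, ring A as above, chain C7–C14); the hydroxymethyl carbon excised in step 12 is called C7a.
Assumption: the 3-methoxy compounds 18, 19, 21, 34 and 35 are carried as C3 epimer mixtures (3RS), because C3 is planarised in step 20.

**Route**

Step 1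
Reactants: 1 (R)-4-benzyloxazolidin-2-one; 2 butanoyl chloride
Product: 3 (R)-4-benzyl-3-butanoyloxazolidin-2-one
Conditions: Et3N, 4-(dimethylamino)pyridine (cat.), CH2Cl2, 0 °C → rt
Reagents that add atoms: none
Why: Amine-catalysed N-acylation of the oxazolidinone by the acid chloride, which forms no stereocentre.

Step 2
Reactants: 3 (R)-4-benzyl-3-butanoyloxazolidin-2-one; 4 3-bromoprop-1-yne
Product: 6 (R)-4-benzyl-3-[(S)-2-ethylpent-4-ynoyl]oxazolidin-2-one, via sodium enolate 5 (not isolated)
Conditions: NaN(SiMe3)2, THF, −78 °C; then 4 (3 equiv), −78 → −40 °C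
Reagents that add atoms: none
Why: Evans asymmetric alkylation, in which the chelated sodium (Z)-enolate is propargylated on the face away from the benzyl group, so that the R auxiliary sets the future C4 as S.

Step 3
Reactants: 6 (R)-4-benzyl-3-[(S)-2-ethylpent-4-ynoyl]oxazolidin-2-one
Product: 7 (S)-2-ethylpent-4-yn-1-ol
Conditions: LiBH4, H2O (1 equiv), Et2O, 0 °C
Reagents that add atoms: none
Why: Reductive cleavage of the N-acyl oxazolidinone by LiBH4 should give the primary alcohol without touching the α-stereocentre and return auxiliary 1.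

Step 4
Reactants: 7 (S)-2-ethylpent-4-yn-1-ol
Product: 8 (S)-2-ethylpent-4-ynal
Conditions: Dess–Martin periodinane, NaHCO3, CH2Cl2, 0 °C → rt; used at once as a solution
Reagents that add atoms: none
Why: Dess–Martin oxidation under buffered, non-enolising conditions should give the α-branched aldehyde without epimerisation at C4.

Step 5
Reactants: 8 (S)-2-ethylpent-4-ynal
Product: 9 (S)-4-(dimethoxymethyl)hex-1-yne
Conditions: HC(OMe)3, MeOH, pyridinium p-toluenesulfonate (cat.), rt
Reagents that add atoms: trimethyl orthoformate, COC(OC)OC; methanol, CO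
Why: Mild acid-catalysed acetalisation with orthoformate as water scavenger masks C3 at the aldehyde oxidation level before any peroxide is made.

Step 6
Reactants: 9 (S)-4-(dimethoxymethyl)hex-1-yne
Product: 11 (S)-5-ethyl-6,6-dimethoxyhex-2-yn-1-ol, via lithium acetylide 10 (not isolated)
Conditions: nBuLi, THF, −78 °C; then (CH2O)n, −78 °C → rt
Reagents that add atoms: formaldehyde (as paraformaldehyde), C=O
Why: Addition of the alkynyllithium to formaldehyde installs C7a as the propargylic alcohol needed to direct the next step, the acetal being inert to base.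

Step 7
Reactants: 11 (S)-5-ethyl-6,6-dimethoxyhex-2-yn-1-ol
Product: 13 (S,Z)-5-ethyl-3-iodo-6,6-dimethoxyhex-2-en-1-ol, via sodium alkenylaluminate 12 (not isolated)
Conditions: NaAlH2(OCH2CH2OMe)2 (1.5 equiv), THF, 0 °C → rt; then I2, −78 → 0 °C; Rochelle salt work-up
Reagents that add atoms: iodine, II
Why: Hydroxyl-directed trans-hydroalumination of the propargylic alcohol places aluminium on C6 in a five-membered alkoxyaluminate, and iodinolysis with retention gives the Z alkenyl iodide with iodine cis to the CH2OH group.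

Step 8
Reactants: 13 (S,Z)-5-ethyl-3-iodo-6,6-dimethoxyhex-2-en-1-ol; 14 diethylzinc
Product: 15 (S,E)-3,5-diethyl-6,6-dimethoxyhex-2-en-1-ol
Conditions: Et2Zn (3 equiv), Pd(PtBu3)2 (5 mol %), THF, 0 °C → rt
Reagents that add atoms: none
Why: Negishi coupling of the alkenyl iodide (as its zinc alkoxide) with retention of geometry puts the C6 ethyl group cis to CH2OH and so gives the E trisubstituted allylic alcohol.

Step 9
Reactants: 15 (S,E)-3,5-diethyl-6,6-dimethoxyhex-2-en-1-ol
Product: 16 [(2R,3R)-3-ethyl-3-[(2S)-2-ethyl-3,3-dimethoxypropyl]oxiran-2-yl]methanol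
Conditions: Ti(OiPr)4 (10 mol %), D-(−)-diethyl tartrate (12 mol %), tBuOOH, 4 Å molecular sieves, CH2Cl2, −20 °C
Reagents that add atoms: tert-butyl hydroperoxide, CC(C)(C)OO
Why: Sharpless asymmetric epoxidation, in which the D-tartrate titanium catalyst delivers oxygen to the alkene face that gives the 2R,3R epoxide of this E 3,3-disubstituted allylic alcohol (reagent control, the C4 centre being remote).

Step 10
Reactants: 16 [(2R,3R)-3-ethyl-3-[(2S)-2-ethyl-3,3-dimethoxypropyl]oxiran-2-yl]methanol
Product: 17 (2R,3S,5S)-3,5-diethyl-3-hydroperoxy-6,6-dimethoxyhexane-1,2-diol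
Conditions: anhydrous H2O2 in Et2O (excess), MoO2(acac)2 (10 mol %), rt; excess H2O2 washed out, crude used
Reagents that add atoms: hydrogen peroxide, OO
Why: Molybdenum-catalysed perhydrolysis of the 2,3-epoxy alcohol, in which H2O2 opens the activated epoxide at the tertiary carbon C6 from the back side, so that inversion of the Sharpless-derived centre should set C6 as S.

Step 11
Reactants: 17 (2R,3S,5S)-3,5-diethyl-3-hydroperoxy-6,6-dimethoxyhexane-1,2-diol
Product: 18 (1R)-1-[(3RS,4S,6S)-4,6-diethyl-3-methoxy-1,2-dioxan-6-yl]ethane-1,2-diol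
Conditions: p-toluenesulfonic acid monohydrate (cat.), CH2Cl2, 0 °C
Reagents that add atoms: none
Why: Acid-catalysed intramolecular transacetalisation, in which the more nucleophilic hydroperoxide displaces one methoxy group of the dimethyl acetal in a 6-exo closure of ring A (O2–C3 bond), C3 forming as an epimer mixture.

Step 12
Reactants: 18 (1R)-1-[(3RS,4S,6S)-4,6-diethyl-3-methoxy-1,2-dioxan-6-yl]ethane-1,2-diol
Product: 19 (3RS,4S,6S)-4,6-diethyl-3-methoxy-1,2-dioxane-6-carbaldehyde
Conditions: NaIO4, THF/H2O, 0 °C → rt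
Reagents that add atoms: none
Why: Periodate glycol cleavage excises C7a and leaves C7 as an aldehyde on the quaternary, non-epimerisable C6, the dialkyl peroxide being inert to periodate.

Step 13
Reactants: 19 (3RS,4S,6S)-4,6-diethyl-3-methoxy-1,2-dioxane-6-carbaldehyde; 20 carbon tetrabromide
Product: 21 (3RS,4S,6S)-6-(2,2-dibromoethenyl)-4,6-diethyl-3-methoxy-1,2-dioxane
Conditions: CBr4 (2 equiv), PPh3 (4 equiv), CH2Cl2, 0 °C, ylide preformed; then Et3N, 19, 0 °C
Reagents that add atoms: none
Why: Corey–Fuchs-type dibromo-olefination with the preformed dibromomethylene ylide, so that no free phosphine meets the peroxide and the amine buffers the acetal.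

Step 14
Reactants: 22 (E)-hex-3-enoic acid; 23 (S)-4-benzyloxazolidin-2-one
Product: 25 (S)-4-benzyl-3-[(E)-hex-3-enoyl]oxazolidin-2-one, via mixed pivalic anhydride 24 (not isolated)
Conditions: tBuCOCl, Et3N, THF, −20 °C; then 23, LiCl, −20 °C → rt
Reagents that add atoms: none
Why: N-acylation through the mixed pivalic anhydride under LiCl/Et3N is mild enough to keep the β,γ-double bond out of conjugation.

Step 15
Reactants: 25 (S)-4-benzyl-3-[(E)-hex-3-enoyl]oxazolidin-2-one; 26 iodoethane
Product: 28 (S)-4-benzyl-3-[(S,E)-2-ethylhex-3-enoyl]oxazolidin-2-one, via sodium dienolate 27 (not isolated)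
Conditions: NaN(SiMe3)2, THF, −78 °C; then EtI (5 equiv), −78 → −30 °C
Reagents that add atoms: none
Why: Evans asymmetric alkylation, in which the chelated Z dienolate is ethylated at the α-carbon on the face away from the benzyl group, so that the S auxiliary sets the future C10 (S in 28, R in the target by priority change).

Step 16
Reactants: 28 (S)-4-benzyl-3-[(S,E)-2-ethylhex-3-enoyl]oxazolidin-2-one
Product: 29 (S,E)-2-ethylhex-3-en-1-ol
Conditions: LiBH4, H2O (1 equiv), Et2O, 0 °C
Reagents that add atoms: none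
Why: Reductive cleavage of the imide by LiBH4 gives the primary alcohol without deconjugation or epimerisation and returns auxiliary 23.

Step 17
Reactants: 29 (S,E)-2-ethylhex-3-en-1-ol
Product: 30 (S,E)-5-(iodomethyl)hept-3-ene
Conditions: I2, PPh3, imidazole, CH2Cl2, 0 °C → rt
Reagents that add atoms: iodine, II
Why: Appel-type iodination by SN2 displacement at the primary carbon, which leaves the adjacent stereocentre and the E alkene untouched.

Step 18
Reactants: 31 trimethylsilyl acetate
Product: 32 1,1-bis(trimethylsilyloxy)ethene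
Conditions: iPr2NLi, Me3SiCl (in situ quench), THF, −78 °C → rt; distillation
Reagents that add atoms: chlorotrimethylsilane, C[Si](C)(C)Cl
Why: O-silylation of the lithium enolate of the silyl ester gives the bis-silyl ketene acetal of acetic acid.

Step 19
Reactants: 21 (3RS,4S,6S)-6-(2,2-dibromoethenyl)-4,6-diethyl-3-methoxy-1,2-dioxane; 30 (S,E)-5-(iodomethyl)hept-3-ene; 14 diethylzinc
Product: 35 (3RS,4S,6S)-6-[(1E,4R,5E)-2,4-diethylocta-1,5-dien-1-yl]-4,6-diethyl-3-methoxy-1,2-dioxane, via alkylzinc iodide 33 (not isolated), via bromoalkene 34 (not isolated)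
Conditions: 30, Zn dust (activated), LiCl, THF, 40 °C, solution decanted from zinc; then 21, PdCl2(DPEphos) (5 mol %), THF, 0 °C → rt; then Pd(PtBu3)2 (5 mol %), Et2Zn (2 equiv), rt
Reagents that add atoms: none
Why: The divalent palladium precatalyst (DPEphos = bis(2-diphenylphosphinophenyl) ether) is reduced by the organozinc to zerovalent palladium, which inserts into the C8–Br bond trans to C6, alkylzinc iodide 33 transmetalates, and reductive elimination forms C8–C9 to give the Z bromoalkene 34. Pd(PtBu3)2 then inserts into the remaining hindered C8–Br bond and Et2Zn delivers ethyl with retention, forming the C8–ethyl bond of 35. The closest known reaction type is the tandem Negishi coupling of 1,1-dibromo-1-alkenes, a trans-selective monoalkylation followed by a stereoretentive second alkylation. No ring closes and no stereocentre is formed; C10 comes unchanged from 30 and the C3 epimer mixture is carried on. The step needs monoalkylation with trans-selectivity in the first coupling, which the shielding of the cis bromine by the quaternary C6 and the bidentate ligand should secure, and retention in the second, which the bulky PtBu3 catalyst should secure, so that the order of addition alone fixes the 7E geometry although ethyl and C9H2 are nearly equal in size. The O1–O2 bond should survive because oxidative addition to the alkenyl C–Br bond is far faster than any reaction at the hindered dialkyl peroxide and no zinc metal reaches the substrate.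

Step 20
Reactants: 35 (3RS,4S,6S)-6-[(1E,4R,5E)-2,4-diethylocta-1,5-dien-1-yl]-4,6-diethyl-3-methoxy-1,2-dioxane; 32 1,1-bis(trimethylsilyloxy)ethene
Product: 37 2-[(3S,4S,6S)-6-[(1E,4R,5E)-2,4-diethylocta-1,5-dien-1-yl]-4,6-diethyl-1,2-dioxan-3-yl]acetic acid, via trimethylsilyl ester 36 (not isolated)
Conditions: 32 (3 equiv), Me3SiOTf (0.3 equiv), CH2Cl2, −78 °C; then aq. NH4Cl
Reagents that add atoms: none
Why: Mukaiyama-type addition, in which Me3SiOTf ionises the C3 methoxy group to a ring A peroxycarbenium ion, the silyl ketene acetal attacks C3 axially on the half-chair that keeps the C4 ethyl group and the C6 dienyl chain pseudoequatorial, which should set C3 as S (acetic acid chain cis to the C4 ethyl group), and the silyl ester 36 is hydrolysed on work-up.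

**Compound list**

1 | (R)-4-benzyloxazolidin-2-one | O=C1N[C@H](Cc2ccccc2)CO1 | starting material
2 | butanoyl chloride | CCCC(=O)Cl | starting material
3 | (R)-4-benzyl-3-butanoyloxazolidin-2-one | CCCC(=O)N1[C@H](Cc2ccccc2)COC1=O | intermediate
4 | 3-bromoprop-1-yne | C#CCBr | starting material
5 | sodium (Z)-enolate of 3 | CC/C=C(\[O-])N1[C@H](Cc2ccccc2)COC1=O.[Na+] | intermediate (not isolated)
6 | (R)-4-benzyl-3-[(S)-2-ethylpent-4-ynoyl]oxazolidin-2-one | C#CC[C@H](CC)C(=O)N1[C@H](Cc2ccccc2)COC1=O | intermediate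
7 | (S)-2-ethylpent-4-yn-1-ol | C#CC[C@H](CC)CO | intermediate
8 | (S)-2-ethylpent-4-ynal | C#CC[C@H](CC)C=O | intermediate
9 | (S)-4-(dimethoxymethyl)hex-1-yne | C#CC[C@H](CC)C(OC)OC | intermediate
10 | lithium acetylide of 9 | [Li]C#CC[C@H](CC)C(OC)OC | intermediate (not isolated)
11 | (S)-5-ethyl-6,6-dimethoxyhex-2-yn-1-ol | OCC#CC[C@H](CC)C(OC)OC | intermediate
12 | sodium bis(2-methoxyethoxy) alkenylaluminate (five-membered O–Al–C6=C7–C7a chelate) | COCCO[Al-]1(OCCOC)OCC=C1C[C@H](CC)C(OC)OC.[Na+] | intermediate (not isolated)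
13 | (S,Z)-5-ethyl-3-iodo-6,6-dimethoxyhex-2-en-1-ol | OC/C=C(\I)C[C@H](CC)C(OC)OC | intermediate
14 | diethylzinc | CC[Zn]CC | starting material
15 | (S,E)-3,5-diethyl-6,6-dimethoxyhex-2-en-1-ol | OC/C=C(\CC)C[C@H](CC)C(OC)OC | intermediate
16 | [(2R,3R)-3-ethyl-3-[(2S)-2-ethyl-3,3-dimethoxypropyl]oxiran-2-yl]methanol | OC[C@H]1O[C@]1(CC)C[C@H](CC)C(OC)OC | intermediate
17 | (2R,3S,5S)-3,5-diethyl-3-hydroperoxy-6,6-dimethoxyhexane-1,2-diol | OC[C@@H](O)[C@@](CC)(OO)C[C@H](CC)C(OC)OC | intermediate
18 | (1R)-1-[(3RS,4S,6S)-4,6-diethyl-3-methoxy-1,2-dioxan-6-yl]ethane-1,2-diol | OC[C@@H](O)[C@]1(CC)C[C@H](CC)C(OC)OO1 | intermediate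
19 | (3RS,4S,6S)-4,6-diethyl-3-methoxy-1,2-dioxane-6-carbaldehyde | O=C[C@]1(CC)C[C@H](CC)C(OC)OO1 | intermediate
20 | carbon tetrabromide | BrC(Br)(Br)Br | starting material
21 | (3RS,4S,6S)-6-(2,2-dibromoethenyl)-4,6-diethyl-3-methoxy-1,2-dioxane | BrC(Br)=C[C@]1(CC)C[C@H](CC)C(OC)OO1 | intermediate
22 | (E)-hex-3-enoic acid | CC/C=C/CC(=O)O | starting material
23 | (S)-4-benzyloxazolidin-2-one | O=C1N[C@@H](Cc2ccccc2)CO1 | starting material
24 | (E)-hex-3-enoic pivalic anhydride | CC/C=C/CC(=O)OC(=O)C(C)(C)C | intermediate (not isolated)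
25 | (S)-4-benzyl-3-[(E)-hex-3-enoyl]oxazolidin-2-one | CC/C=C/CC(=O)N1[C@@H](Cc2ccccc2)COC1=O | intermediate
26 | iodoethane | CCI | starting material
27 | sodium (Z)-dienolate of 25 | CC/C=C/C=C(\[O-])N1[C@@H](Cc2ccccc2)COC1=O.[Na+] | intermediate (not isolated)
28 | (S)-4-benzyl-3-[(S,E)-2-ethylhex-3-enoyl]oxazolidin-2-one | CC/C=C/[C@H](CC)C(=O)N1[C@@H](Cc2ccccc2)COC1=O | intermediate
29 | (S,E)-2-ethylhex-3-en-1-ol | CC/C=C/[C@H](CC)CO | intermediate
30 | (S,E)-5-(iodomethyl)hept-3-ene | CC/C=C/[C@H](CC)CI | intermediate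
31 | trimethylsilyl acetate | CC(=O)O[Si](C)(C)C | starting material
32 | 1,1-bis(trimethylsilyloxy)ethene | C=C(O[Si](C)(C)C)O[Si](C)(C)C | intermediate
33 | [(S,E)-2-ethylhex-3-en-1-yl]zinc iodide | CC/C=C/[C@H](CC)C[Zn]I | intermediate (not isolated)
34 | (3RS,4S,6S)-6-[(1Z,4R,5E)-2-bromo-4-ethylocta-1,5-dien-1-yl]-4,6-diethyl-3-methoxy-1,2-dioxane | CC/C=C/[C@H](CC)C/C(Br)=C/[C@]1(CC)C[C@H](CC)C(OC)OO1 | intermediate (not isolated)
35 | (3RS,4S,6S)-6-[(1E,4R,5E)-2,4-diethylocta-1,5-dien-1-yl]-4,6-diethyl-3-methoxy-1,2-dioxane | CC/C=C/[C@H](CC)C/C(=C/[C@]1(CC)C[C@H](CC)C(OC)OO1)CC | intermediate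
36 | trimethylsilyl 2-[(3S,4S,6S)-6-[(1E,4R,5E)-2,4-diethylocta-1,5-dien-1-yl]-4,6-diethyl-1,2-dioxan-3-yl]acetate | CC/C=C/[C@H](CC)C/C(=C/[C@]1(CC)C[C@H](CC)[C@H](CC(=O)O[Si](C)(C)C)OO1)CC | intermediate (not isolated)
37 | 2-[(3S,4S,6S)-6-[(1E,4R,5E)-2,4-diethylocta-1,5-dien-1-yl]-4,6-diethyl-1,2-dioxan-3-yl]acetic acid | CC/C=C/[C@H](CC)C/C(=C/[C@]1(CC)C[C@H](CC)[C@H](CC(=O)O)OO1)CC | target

**Step count**

Total: 20 steps. Longest linear sequence: 15 steps (steps 1–13, 19, 20).

**Steps most likely to fail**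

Step 10. The tertiary epoxide carbon may ionise before H2O2 arrives, which would erode the inversion at C6. H2O2 may also attack C7, or the β-hydroxy hydroperoxide may fragment across C6–C7 under the catalyst. The fallback sets out from 16 and comes back at 18. It delivers the peroxide from a tether instead of from solution. Compound 16 would be treated with a small excess of anhydrous ethereal H2O2 and catalytic camphorsulfonic acid, so that one methoxy group of the acetal is exchanged for a hydroperoxy group. This gives [(2R,3R)-3-ethyl-3-[(2S)-2-ethyl-3-hydroperoxy-3-methoxypropyl]oxiran-2-yl]methanol F1. Under the same acid the tethered hydroperoxide should open the epoxide by 6-exo attack at C6 with enforced back-side geometry, which gives 18 directly.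

Step 19. Both bromines may react with the alkylzinc, or the trans-selectivity may be low next to the very hindered C6. The alkene may isomerise or undergo hydrodebromination through β-hydride elimination in the ethylation, and low-valent palladium or the zinc reagents may cleave the O–O bond. The fallback sets out from 19 and 30 and comes back at 35. It forms C7=C8 by a Stork–Zhao-type iodo-olefination. Iodide 30 would be heated with PPh3 to [(S,E)-2-ethylhex-3-en-1-yl]triphenylphosphonium iodide F2. nBuLi would give [(S,E)-2-ethylhex-3-en-1-ylidene]triphenylphosphorane F3, iodine [(2S,3E)-2-ethyl-1-iodohex-3-en-1-yl]triphenylphosphonium iodide F4, and NaN(SiMe3)2 [(2S,3E)-2-ethyl-1-iodohex-3-en-1-ylidene]triphenylphosphorane F5. Ylide F5 should olefinate aldehyde 19 Z-selectively to (3RS,4S,6S)-6-[(1Z,4R,5E)-4-ethyl-2-iodoocta-1,5-dien-1-yl]-4,6-diethyl-3-methoxy-1,2-dioxane F6, in which C9 is already trans to C6. A single Negishi coupling of F6 with Et2Zn 14 and Pd(PtBu3)2, with retention, would then give 35.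

Step 20. The ketene acetal may add to the wrong face of the peroxycarbenium ion, giving the C3 epimer. The Lewis acid may also ionise the tertiary, allylic C6–O1 bond of the dienyl-substituted peroxide. The fallback sets out from 21 and comes back at 37. It moves the C2–C3 bond formation ahead of the couplings, where the electron-poor dibromovinyl group does not support a cation at C6. Compound 21 would be treated with commercial 1-methoxy-1-(trimethylsilyloxy)ethene and Me3SiOTf in CH2Cl2 at −78 °C to give methyl 2-[(3S,4S,6S)-6-(2,2-dibromoethenyl)-4,6-diethyl-1,2-dioxan-3-yl]acetate F7, from which a C3 epimer could be removed by chromatography. The sequence of step 19 (alkylzinc 33, then Et2Zn 14) would then be run on F7. It should pass through methyl 2-[(3S,4S,6S)-6-[(1Z,4R,5E)-2-bromo-4-ethylocta-1,5-dien-1-yl]-4,6-diethyl-1,2-dioxan-3-yl]acetate F8 and give methyl 2-[(3S,4S,6S)-6-[(1E,4R,5E)-2,4-diethylocta-1,5-dien-1-yl]-4,6-diethyl-1,2-dioxan-3-yl]acetate F9. Saponification of F9 with LiOH in THF/H2O at 0 °C and acidification would give 37.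

**Further compounds**

F1 | step 10 | [(2R,3R)-3-ethyl-3-[(2S)-2-ethyl-3-hydroperoxy-3-methoxypropyl]oxiran-2-yl]methanol | OC[C@H]1O[C@]1(CC)C[C@H](CC)C(OC)OO
F2 | step 19 | [(S,E)-2-ethylhex-3-en-1-yl]triphenylphosphonium iodide | CC/C=C/[C@H](CC)C[P+](c1ccccc1)(c1ccccc1)c1ccccc1.[I-]
F3 | step 19 | [(S,E)-2-ethylhex-3-en-1-ylidene]triphenylphosphorane | CC/C=C/[C@H](CC)C=P(c1ccccc1)(c1ccccc1)c1ccccc1
F4 | step 19 | [(2S,3E)-2-ethyl-1-iodohex-3-en-1-yl]triphenylphosphonium iodide | CC/C=C/[C@H](CC)C(I)[P+](c1ccccc1)(c1ccccc1)c1ccccc1.[I-]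
F5 | step 19 | [(2S,3E)-2-ethyl-1-iodohex-3-en-1-ylidene]triphenylphosphorane | CC/C=C/[C@H](CC)C(I)=P(c1ccccc1)(c1ccccc1)c1ccccc1
F6 | step 19 | (3RS,4S,6S)-6-[(1Z,4R,5E)-4-ethyl-2-iodoocta-1,5-dien-1-yl]-4,6-diethyl-3-methoxy-1,2-dioxane | CC/C=C/[C@H](CC)C/C(I)=C/[C@]1(CC)C[C@H](CC)C(OC)OO1
F7 | step 20 | methyl 2-[(3S,4S,6S)-6-(2,2-dibromoethenyl)-4,6-diethyl-1,2-dioxan-3-yl]acetate | BrC(Br)=C[C@]1(CC)C[C@H](CC)[C@H](CC(=O)OC)OO1
F8 | step 20 | methyl 2-[(3S,4S,6S)-6-[(1Z,4R,5E)-2-bromo-4-ethylocta-1,5-dien-1-yl]-4,6-diethyl-1,2-dioxan-3-yl]acetate | CC/C=C/[C@H](CC)C/C(Br)=C/[C@]1(CC)C[C@H](CC)[C@H](CC(=O)OC)OO1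
F9 | step 20 | methyl 2-[(3S,4S,6S)-6-[(1E,4R,5E)-2,4-diethylocta-1,5-dien-1-yl]-4,6-diethyl-1,2-dioxan-3-yl]acetate | CC/C=C/[C@H](CC)C/C(=C/[C@]1(CC)C[C@H](CC)[C@H](CC(=O)OC)OO1)CC
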